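I began with an easy step: I laid Sunday's run beside Wednesday's, which had the same charges of X and D, and looked for one stage reached in both. Q stood at 61.5 % after 8.00 h at 0 °C and at 61.4 % after 1.67 d at −15 °C, although Sunday's L was higher. So I read a clock factor of 5.01, the number of times shorter the same stage took in the warmer flask. In logarithms that was 0.700 powers of ten per 15.0 K, an Arrhenius shift read from scattered readings.

| flask | X | D | L | temperature | remark | time |
|---|---|---|---|---|---|---|
| Wednesday's | 0.23 M | 0.23 M | 0.069 M | −15 °C | run made earlier |  |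
| Thursday's | 0.15 M | 0.23 M | 0.069 M | 0 °C | run made earlier |  |
| Tuesday's | 0.35 M | 0.23 M | 0.069 M | −15 °C | run made earlier |  |
| Sunday's | 0.23 M | 0.23 M | 0.10 M | 0 °C | run made earlier |  |
| beta | 0.23 M | 0.230 M | 0.0690 M | 0 °C | everything together at the start | 2.0 d |
| delta | 0.23 M | 0.230 M (fed, over 20 h) | 0.0690 M | 0 °C | all else is in the flask from the start; the feed brings no volume worth counting | 2.0 d |
| zeta | 0.23 M (fed, over 20 h) | 0.230 M | 0.0690 M | 0 °C | all else is in the flask from the start; the feed brings no volume worth counting | 2.0 d |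
| gamma | 0.23 M (fed, over 20 h) | 0.230 M | 0.0690 M |  | the addition at −40 °C, then warmed to 0 °C; the feed brings no volume worth counting | 2.0 d |

- Wednesday's (time / d: Q / %, X / %): 0.417: 30.7, 30.5; 0.833: 47.3, 23.8; 1.25: 56.9, 17.6; 1.67: 61.4, 14.3; 2.00: 65.2, 12.4; 2.50: 67.2, 8.8
- Thursday's (time / h: Q / %, X / %): 2.50: 43.6, 28.0; 8.00: 70.0, 10.8; 15.0: 81.5, 3.8; 20.0: 84.1, 4.2; 30.0: 84.8, 1.0; 40.0: 86.9, 0.8
- Tuesday's (time / d: Q / %, X / %): 0.500: 32.4, 29.7; 1.04: 45.2, 22.3; 1.67: 51.4, 18.1; 2.00: 52.8, 15.6; 2.50: 57.8, 13.8; 4.00: 59.1, 11.1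
- Sunday's (time / h: Q / %, X / %): 8.00: 61.5, 13.2; 15.0: 70.7, 8.3; 25.0: 72.7, 3.2; 30.0: 74.7, 3.6; 40.0: 74.8, 1.8

(standard deviation of a reading: 1 percentage point)

* the flask with the highest amount of Q, in percent of the X charged ("all alike" if they lie within 1.5 percentage points) (beta / delta / zeta / gamma / all alike)
* final Q, as a percentage of the X charged, in beta
* final Q, as a percentage of the X charged, in delta
* final Q, as a percentage of the X charged, in zeta
* final Q, as a percentage of the X charged, in gamma

- what was read earlier has a scatter of 1 percentage point, one standard deviation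

I then ran the flask in slow motion at 0 °C. In the first instants, Thursday's run after 2.50 h had X at 28.0 %, while 28.4 % of the X charged was neither X nor Q, about as much as the X itself. I took this to be an unread form standing in balance with X. In the middle, Q climbed quickly, reaching 81.5 % by 15.0 h. At the end it crept, gaining 2.1 percentage points between 30.0 h and 40.0 h.

Sunday's run, with more X and L than Thursday's, ended at 74.8 %, so I put beta, with Sunday's X and Thursday's L, above that. For gamma, the drop to −40 °C was 1.87 powers of ten, a slowing by 73.5. Its feed of 20 h was therefore worth 0.272 h at 0 °C, hardly any of the time asked. That made gamma a beta with 28.0 h at 0 °C, and I set it below beta by about Thursday's late gain. My own reckoning stopped there: I put no figure on delta or zeta, the two flasks fed at 0 °C.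

The forecast, unlike my reckoning, put a figure on each flask: 78 %, 70 %, 85 % and 76 % for beta, delta, zeta and gamma, with zeta on top: “keeps X low, so least waste”.

The flasks gave 77.4 %, 61.6 %, 67.9 % and 75.5 % in that order, with beta on top.

    2 X → Z (k = 0.310 M⁻¹ h⁻¹, Ea = 79.0 kJ mol⁻¹)
    L + G → E (k = 0.360 M⁻¹ h⁻¹, Ea = 71.0 kJ mol⁻¹)
    X ⇌ G, settled at all times (K = 0.930, ΔH = −2.00 kJ mol⁻¹)
    D → J (k = 0.0220 h⁻¹, Ea = 96.0 kJ mol⁻¹)
    D + G → Q (k = 2.50 M⁻¹ h⁻¹, Ea = 68.0 kJ mol⁻¹)
    (constants at 0 °C)

Gamma, worth 28.0 h on the clock, stood 1.9 points below beta, with X at 4.12 % against 2.36 %. The neighbouring flask, beta kept at 25 °C, took the same reckoning: 1.17 powers of ten, a factor of 14.7. Its 2.0 d therefore counted as 29.3 d at 0 °C, longer than beta's simulated 20.0 d. X stood at 0.0675 % in the neighbour and 0.0477 % in that long beta, but Q stood at 64.8 % in the neighbour against 78.5 % in long beta.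

The runs are simulated for substances that don't exist; the scatter is artificial.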